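**Retrosynthetic overview**

- The target is cut at its two outer Ar–CH2–C(ring) bonds and, in the same operation, through each terminal ring at C2–C3 and C5–C6. This gives a tetra-aryl bis(Mannich base), two molecules of heptane-2,4-dione and two of dimethyl 2,2-dimethylmalonate.
- Enabling feature: each terminal ring is a 2-butanoylcyclohexane-1,3,5-trione. Its quaternary C4 (CMe2) lies between the carbonyl carbons C3 and C5, a dimethylmalonyl unit. C6–C1–C2, with the butanoyl group on C2, is the carbon chain of heptane-2,4-dione. After closure, C6–H between C1=O and C5–OH is the only nucleophilic carbon left and takes up the benzylic CH2.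
- The tetra-aryl core is cut at its two outer diarylmethane bonds into the methylene-bridged dimer of butyrylphloroglucinol and two bis-Mannich monomers, all from butyrylphloroglucinol, formaldehyde and dimethylamine.
- Ring order: the four benzene rings are bought with butyrylphloroglucinol; the two terminal carbocycles are the only rings made, and both are closed in the last step.

Key step: step 4

Assumption: the target and all triketone or phenol intermediates are drawn in one tautomeric form; the target has no stereocentre, so no configuration has to be set or kept.

**Step 1**
Reactants: 1 butyrylphloroglucinol (1-(2,4,6-trihydroxyphenyl)butan-1-one, two molecules); 2 formaldehyde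
Product: 3 methylene-bridged dimer of 1 (one CH2 joining C3 of two butyrylphloroglucinol rings, one free ring CH left on each)
Conditions: 2 (37% aq., 1 equiv), 1 (2.5 equiv), 1% aq. NaOH (2.5 equiv), 0 °C, 15 min; then 1 M HCl
Reagents that add atoms: formaldehyde, C=O; butyrylphloroglucinol, CCCC(=O)c1c(O)cc(O)cc1O
Why: Lederer–Manasse hydroxymethylation of one molecule of 1 followed by o-quinone methide capture by a second molecule of 1 should give the diarylmethane (two molecules of 1 and one of 2 per molecule of 3), and the excess of 1 should hold the condensation at the dimer.

**Step 2**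
Reactants: 1 butyrylphloroglucinol; 2 formaldehyde; 4 dimethylamine
Product: 5 bis-Mannich monomer (1-{3,5-bis[(dimethylamino)methyl]-2,4,6-trihydroxyphenyl}butan-1-one)
Conditions: 4 (40% aq., 2.4 equiv) and 2 (37% aq., 2.2 equiv) premixed, EtOH, 0 °C; then 1, 0 °C to rt
Reagents that add atoms: formaldehyde, C=O; dimethylamine, CNC
Why: a twofold phenolic Mannich reaction at the two equivalent free ring carbons of 1 should occur, and premixing the amine and formaldehyde should suppress diarylmethane formation.

**Step 3**
Reactants: 3 methylene-bridged dimer; 5 bis-Mannich monomer (two molecules)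
Product: 6 tetra-aryl bis(Mannich base) (four butyrylphloroglucinol rings joined by three CH2 bridges, one CH2NMe2 on each terminal ring, no free ring CH)
Conditions: 5 (8 equiv), 1,4-dioxane, 80 °C, N2, slow addition of 3
Reagents that add atoms: bis-Mannich monomer, CCCC(=O)c1c(O)c(CN(C)C)c(O)c(CN(C)C)c1O
Why: thermal loss of dimethylamine from one arm of each of two molecules of 5 should give o-quinone methides that are captured by the free ring CH at each end of 3 (Friedel–Crafts-type conjugate addition), and the excess of 5 should cap both ends before chains can grow.

**Step 4**
Reactants: 6 tetra-aryl bis(Mannich base); 7 heptane-2,4-dione; 8 dimethyl 2,2-dimethylpropanedioate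
Product: 12 target hexamer CNP0237140.0, via heptane-2,4-dione dianion 9 (not isolated), via open-chain triketo ester 10 (not isolated), via butyrylfilicinic acid 11 (not isolated)
Conditions: 7 (3 equiv), LiN(iPr)2 (9 equiv), THF, −78 to 0 °C; 8 (3.3 equiv, slow addition), 0 to 66 °C; then AcOH, MeOH, 6 (1 equiv), 60 °C
Reagents that add atoms: heptane-2,4-dione, CCCC(=O)CC(C)=O; dimethyl 2,2-dimethylpropanedioate, COC(=O)C(C)(C)C(=O)OC
Why: LiN(iPr)2 should convert 7 into its 1,3-dianion 9, whose terminal carbanion acylates one ester of the non-enolisable diester 8 (crossed Claisen γ-acylation of a β-diketone dianion, forming C5–C6) to give 10; the doubly activated central carbon then attacks the second ester (intramolecular Claisen, Dieckmann-type, forming C2–C3), a formal (3+3) annulation that is the laboratory counterpart of the Claisen cyclisation of 3,5,7-triketo esters to acylphloroglucinols. Each terminal ring is closed in the 6-exo-trig mode, and loss of methoxide followed by deprotonation to the stabilised dianion of 11 should make the closure irreversible. After buffering with AcOH, each Mannich terminus of 6 should lose dimethylamine to a transient o-quinone methide that is captured at C6 of 11 (conjugate addition, the Mannich-base way of making methylene bridges between acylfilicinic acids and acylphloroglucinols), so that two rings and six C–C bonds are made in one flask. No stereocentre is formed. The selectivities needed are methyl-over-methylene deprotonation of 7 (kinetic removal of the less substituted γ-proton), ring closure ahead of a second intermolecular acylation (six-membered transition state, slow addition of 8), and a single site of C-alkylation. The last is secured because C6 is the only ring CH of 11 and every aromatic carbon of 6 is already substituted; 7 is fully consumed before 6 is added, so no open-chain diketone competes for the quinone methide.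

**Compound list**

1 | butyrylphloroglucinol, 1-(2,4,6-trihydroxyphenyl)butan-1-one | CCCC(=O)c1c(O)cc(O)cc1O | starting material
2 | formaldehyde | C=O | starting material
3 | 1,1'-[methylenebis(2,4,6-trihydroxybenzene-3,1-diyl)]dibutan-1-one (methylene-bridged dimer) | CCCC(=O)c1c(O)cc(O)c(Cc2c(O)cc(O)c(C(=O)CCC)c2O)c1O | intermediate
4 | dimethylamine | CNC | starting material
5 | 1-{3,5-bis[(dimethylamino)methyl]-2,4,6-trihydroxyphenyl}butan-1-one (bis-Mannich monomer) | CCCC(=O)c1c(O)c(CN(C)C)c(O)c(CN(C)C)c1O | intermediate
6 | tetra-aryl bis(Mannich base): linear tetramer of butyrylphloroglucinol with three CH2 bridges and a CH2NMe2 group on each terminal ring | CN(C)Cc1c(O)c(Cc2c(O)c(Cc3c(O)c(Cc4c(O)c(CN(C)C)c(O)c(C(=O)CCC)c4O)c(O)c(C(=O)CCC)c3O)c(O)c(C(=O)CCC)c2O)c(O)c(C(=O)CCC)c1O | intermediate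
7 | heptane-2,4-dione | CCCC(=O)CC(C)=O | starting material
8 | dimethyl 2,2-dimethylpropanedioate | COC(=O)C(C)(C)C(=O)OC | starting material
9 | dilithium 1,3-dianion of heptane-2,4-dione | [Li+].[Li+].[CH2-]C(=O)[CH-]C(=O)CCC | intermediate
10 | methyl 2,2-dimethyl-3,5,7-trioxodecanoate (open-chain triketo ester, present in the flask as its lithium enolate, drawn neutral) | COC(=O)C(C)(C)C(=O)CC(=O)CC(=O)CCC | intermediate
11 | butyrylfilicinic acid, 2-butanoyl-3,5-dihydroxy-4,4-dimethylcyclohexa-2,5-dien-1-one (present in the flask as its lithium enolate, drawn neutral) | CCCC(=O)C1=C(O)C(C)(C)C(O)=CC1=O | intermediate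
12 | target hexamer CNP0237140.0: two butyrylfilicinic acid rings and four butyrylphloroglucinol rings joined in a row by five CH2 bridges | CCCC(=O)C1=C(O)C(C)(C)C(O)=C(Cc2c(O)c(Cc3c(O)c(Cc4c(O)c(Cc5c(O)c(CC6=C(O)C(C)(C)C(O)=C(C(=O)CCC)C6=O)c(O)c(C(=O)CCC)c5O)c(O)c(C(=O)CCC)c4O)c(O)c(C(=O)CCC)c3O)c(O)c(C(=O)CCC)c2O)C1=O | target

**Step count and risks**

Total step count: 4. Longest linear sequence: 3 steps (1 to 3 to 6 to 12, steps 1, 3 and 4).

Steps most likely to fail:

Step 4. The annulation may stop halfway through proton transfer from the first acylation product to unreacted dianion. Deprotonation of 7 may also occur on the propyl side, closure may take place through oxygen instead of carbon, and the diarylmethane bridges may exchange under base or heat during the coupling stage. Fallback: the fallback sets out from 7, 8 and 6 and comes back at 12. The annulation is run alone (LiN(iPr)2, THF, then acidic work-up) and butyrylfilicinic acid 11 is isolated and purified. In a separate flask 6 is quaternised with iodomethane (acetone, rt) to the bis(trimethylammonium) diiodide F1. F1 is then stirred with 11 (2.5 equiv) and NaHCO3 in aqueous THF at rt, where the quinone methide forms under mild base without heating.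

Step 3. Chain growth may compete with end-capping, because the product still carries two Mannich arms and the singly coupled intermediate carries both a free ring CH and a Mannich arm; retro-Mannich loss of an aminomethyl group would add further nucleophilic sites. Fallback: the fallback sets out from 3 and comes back at 6, with the polarity of the union reversed. 3 is aminomethylated at both free ring positions with 2 and 4 to the dimer bis-Mannich base F2. F2 is heated in dioxane with a large excess of 1 to give the tetramer F3, which has a free ring CH at each end. Exhaustive aminomethylation of F3 with 2 and 4 then gives 6.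

Step 1. Condensation may run past the dimer to higher oligomers, because the product keeps two reactive ring positions. Fallback: the fallback sets out from 1 and comes back at 3. 1 in excess is treated with one equivalent each of 2 and 4 (EtOH, 0 °C) to give the mono-Mannich base F4. F4 is then heated in the same excess of 1 (dioxane, 80 °C), so that the electrophile is formed in a controlled amount and captured by 1.

**Further compounds**

F1 | step 4 | bis(trimethylammonium) diiodide of 6 | C[N+](C)(C)Cc1c(O)c(Cc2c(O)c(Cc3c(O)c(Cc4c(O)c(C[N+](C)(C)C)c(O)c(C(=O)CCC)c4O)c(O)c(C(=O)CCC)c3O)c(O)c(C(=O)CCC)c2O)c(O)c(C(=O)CCC)c1O.[I-].[I-]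
F2 | step 3 | dimer bis-Mannich base, 3 with a CH2NMe2 group on the free carbon of each ring | CCCC(=O)c1c(O)c(CN(C)C)c(O)c(Cc2c(O)c(CN(C)C)c(O)c(C(=O)CCC)c2O)c1O
F3 | step 3 | linear tetramer of butyrylphloroglucinol with three CH2 bridges and a free CH on each terminal ring | CCCC(=O)c1c(O)cc(O)c(Cc2c(O)c(Cc3c(O)c(Cc4c(O)cc(O)c(C(=O)CCC)c4O)c(O)c(C(=O)CCC)c3O)c(O)c(C(=O)CCC)c2O)c1O
F4 | step 1 | mono-Mannich base, 1-{3-[(dimethylamino)methyl]-2,4,6-trihydroxyphenyl}butan-1-one | CCCC(=O)c1c(O)cc(O)c(CN(C)C)c1O
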